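I began from slowness: the plain coupling of starting material with dissolved coupling partner looked too slow for this flask.

starting material 0.050 M; gas 3.5 mM (held); time 15 d

    starting material + coupling partner → product (k1 = 0.108 M⁻¹ h⁻¹)
    coupling partner → decomposed reagent (k2 = 0.243 h⁻¹)
    starting material + coupling partner + product → 2 product (k3 = 15100 M⁻² h⁻¹)
    gas ⇌ coupling partner, rate k4*(csat - [coupling partner]) (k4 = 8.11 h⁻¹, csat = 3.5 mM)

- at the start none of coupling partner is dissolved
- the reaction counts as stopped when no species that holds the starting material changes by six tenths of a point or more over the second half of the time
- run time (flask): 15 d

- which holds at 15 d: what has brought the reaction to rest, or that it has not come to rest (forward and back rates have come level / all of the starting material has reacted / it is still moving)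
- how much of the starting material has reacted by 15 d
- how much product there is at 15 d, in percent of the starting material charged

Transfer from the gas outpaces decomposition, so I took the dissolved level c, where the two balance, as the saturation concentration times transfer over transfer plus decomposition: 3.40 mM. At that level the plain coupling is pseudo-first-order, and it gives the starting material a half-life of 78.7 d, longer than the run of 15 d.

But product speeds its own formation, so I followed f, the fraction left. Once product has taken over, f falls at r = 2.57 h⁻¹, which is 6990 times the plain rate. The logarithm of that ratio over r is the wait for half the charge to react, and the logarithm of 50 over r takes f on to a fiftieth. Their sum is the clearing time T, the time until under a fiftieth of the charge is left: 0.207 d. As T is far shorter than the run and no step consumes product, I expected the product to take up the charge.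

The forecast said all of the starting material has reacted, with conversion 100% (99.5% to 100%) and yield 100% (99.5% to 100%), since “the product-autocatalysed step then takes off within hours”.

The simulation gave all of the starting material has reacted, with conversion 100% and yield 100%.

In the first flask the starting material crossed the mark I had reckoned T for at 0.283 d, later than T. With 0.085 M of starting material in the neighbouring flask, the same reckoning gives T = 0.127 d, shorter than in the first flask and far shorter than the run. At 15.0 d that neighbouring flask held 100% product and 0% of its starting material.

(All constants were chosen freely; the flask was simulated.)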